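**Plan**

1. Retrosynthesis: the three MOM acetals come off last. The C6–C(=O) bond between ring A and the ketone is cut to a ring A aryllithium and a ring B Weinreb amide. Ring C (the dihydropyran) is cut at two bonds at once, O1–C8a and C4–C4a, to a 3,5-dioxygenated aryne and the C5 unit 4-chloro-2-methylbutan-2-ol. The ring B aryl–prenyl bond is cut to an aryl bromide and prenylzinc bromide.
2. Enabling feature: O1 and C4 of ring C sit on the adjacent ring A carbons C8a and C4a; C4a has the C5 oxygen as neighbour and C8a has an unsubstituted CH (C8). This is the pattern left by a 3-alkoxyaryne that takes an oxygen nucleophile at its distal carbon and a carbon electrophile at the proximal one. The quaternary C2 and primary C4 make the partner a tertiary alkoxide carrying a primary chloride.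
3. Forward, fragment 1: bis-MOM protection of 5-bromoresorcinol, then the aryne annulation, which builds ring C on ring A in one step.
4. Forward, fragment 2: methyl 3-(4-hydroxyphenyl)propanoate is ortho-brominated, MOM-protected, prenylated by a linear-selective Negishi coupling and converted to the Weinreb amide.
5. Union and end game: lithiation of ring A at C6 (between the two OMOM groups), acylation by the Weinreb amide, then removal of the acetals with dilute acid.
6. Stereochemistry: the target has no stereocentre and no stereogenic double bond, so none has to be set.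

Key step: step 2

Remark: 5-bromoresorcinol, 4-chloro-2-methylbutan-2-ol, methyl 3-(4-hydroxyphenyl)propanoate and prenyl bromide are taken to be catalogue chemicals; chroman locants (O1, C2 to C8a) are used for rings A and C throughout.

**Route**

Step 1
Reactants: 1 5-bromobenzene-1,3-diol (5-bromoresorcinol)
Product: 2 1-bromo-3,5-bis(methoxymethoxy)benzene
Conditions: MOMCl (2.5 equiv), i-Pr2NEt (3 equiv), CH2Cl2, 0 °C to rt
Reagents that add atoms: chloromethyl methyl ether (MOMCl), COCCl
Why: O-alkylation of both phenols by the chloromethyl ether (MOM protection) is routine, and the acetal is chosen because it survives lithium bases, directs the later ortho-lithiation and leaves under acid mild enough for the prenyl group.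

Step 2
Reactants: 2 1-bromo-3,5-bis(methoxymethoxy)benzene; 3 4-chloro-2-methylbutan-2-ol
Product: 7 5,7-bis(methoxymethoxy)-2,2-dimethylchromane, via lithium alkoxide 4 (not isolated), via aryne 5 (not isolated), via aryllithium 6 (not isolated)
Conditions: 3 (3 equiv), 2,2,6,6-tetramethylpiperidine (2.5 equiv), n-BuLi (5.5 equiv), THF, −78 °C; then 2, −78 °C to rt
Reagents that add atoms: none
Why: Proposed new method: lithium 2,2,6,6-tetramethylpiperidide removes the ring proton of 2 that lies between Br and an OMOM group, loss of LiBr gives the 3,5-dialkoxyaryne 5, the tertiary alkoxide 4 adds through oxygen to the aryne carbon remote from the flanking OMOM group, and the aryllithium 6 so formed displaces the primary chloride of its own side chain, so that the O1–C8a and C4–C4a bonds arise in one flask. The closest known reaction types are the addition of tert-alkoxides to arynes made by dehydrohalogenation (tert-butoxide and bromobenzene to tert-butyl phenyl ether), the Parham cyclialkylation of o-lithioaryl ω-haloalkyl ethers to chromans, and aryne annulations by a tethered nucleophile–electrophile pair (salicylate plus aryne to xanthone); what is new is their union with an aliphatic γ-chloro alkoxide. Ring C closes by a 6-exo-tet SN2 displacement, and no stereocentre is formed. The selectivity needed is regiochemical: the inductively withdrawing OMOM oxygen beside the triple bond distorts the aryne so that the nucleophile enters at the distal carbon and the carbanion sits ortho to oxygen, which puts O1 on C8a (next to C8–H) and C4 on C4a (next to the C5 oxygen), and because 2 is symmetric both possible dehydrobrominations give the same aryne. Chemoselectivity rests on the carbanion appearing only after C–O bond formation and already placed for six-membered ring closure, so alkylation should outrun proton return from the amine, while the hindered amide base adds slowly to arynes and the lithium alkoxide is too weak a nucleophile to close the four-membered oxetane at or below room temperature.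

Step 3
Reactants: 8 methyl 3-(4-hydroxyphenyl)propanoate
Product: 9 methyl 3-(3-bromo-4-hydroxyphenyl)propanoate
Conditions: NBS (1.0 equiv), MeCN, 0 °C to rt
Reagents that add atoms: N-bromosuccinimide (NBS), O=C1CCC(=O)N1Br
Why: Electrophilic aromatic bromination goes ortho to the free phenol because the para position carries the side chain, and one equivalent of reagent should hold it at monobromination.

Step 4
Reactants: 9 methyl 3-(3-bromo-4-hydroxyphenyl)propanoate
Product: 10 methyl 3-[3-bromo-4-(methoxymethoxy)phenyl]propanoate
Conditions: MOMCl (1.5 equiv), i-Pr2NEt (2 equiv), CH2Cl2, 0 °C to rt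
Reagents that add atoms: chloromethyl methyl ether (MOMCl), COCCl
Why: MOM protection of the phenol removes the acidic proton before the organozinc, Grignard and organolithium steps and matches the protecting groups of ring A for a single final deprotection.

Step 5
Reactants: 10 methyl 3-[3-bromo-4-(methoxymethoxy)phenyl]propanoate; 11 1-bromo-3-methylbut-2-ene (prenyl bromide)
Product: 13 methyl 3-[4-(methoxymethoxy)-3-(3-methylbut-2-en-1-yl)phenyl]propanoate, via prenylzinc bromide 12 (not isolated)
Conditions: 11, Zn dust, LiCl, THF, 0 °C; then 10, Pd(OAc)2 (2 mol %), CPhos (4 mol %), THF, rt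
Reagents that add atoms: none
Why: Negishi cross-coupling of an allylic zinc halide with an aryl bromide, in which the bulky biarylphosphine on palladium should steer reductive elimination to the unsubstituted allyl terminus and so give the linear prenyl arene, while the ester and the acetal are tolerated by the organozinc reagent.

Step 6
Reactants: 13 methyl 3-[4-(methoxymethoxy)-3-(3-methylbut-2-en-1-yl)phenyl]propanoate
Product: 14 N-methoxy-3-[4-(methoxymethoxy)-3-(3-methylbut-2-en-1-yl)phenyl]-N-methylpropanamide
Conditions: MeNH(OMe)·HCl (1.5 equiv), i-PrMgCl (3 equiv), THF, −20 to 0 °C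
Reagents that add atoms: N,O-dimethylhydroxylamine hydrochloride, CNOC.Cl
Why: Direct aminolysis of the methyl ester by the magnesium amide of N,O-dimethylhydroxylamine (Weinreb amide synthesis) is fast at low temperature and leaves the acetal and the trisubstituted alkene untouched.

Step 7
Reactants: 7 5,7-bis(methoxymethoxy)-2,2-dimethylchromane; 14 N-methoxy-3-[4-(methoxymethoxy)-3-(3-methylbut-2-en-1-yl)phenyl]-N-methylpropanamide
Product: 16 1-[5,7-bis(methoxymethoxy)-2,2-dimethyl-3,4-dihydro-2H-chromen-6-yl]-3-[4-(methoxymethoxy)-3-(3-methylbut-2-en-1-yl)phenyl]propan-1-one, via C6 aryllithium 15 (not isolated)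
Conditions: 7 (1.2 equiv), n-BuLi (1.15 equiv), THF, 0 °C; then 14, −78 to 0 °C; aq NH4Cl
Reagents that add atoms: none
Why: Directed ortho-metalation should occur at C6, the only ring position flanked by two chelating OMOM groups (C8 has one OMOM group and the weaker ring ether oxygen), and the aryllithium is then acylated by the Weinreb amide, whose chelated tetrahedral adduct stops the addition at the ketone.

Step 8
Reactants: 16 1-[5,7-bis(methoxymethoxy)-2,2-dimethyl-3,4-dihydro-2H-chromen-6-yl]-3-[4-(methoxymethoxy)-3-(3-methylbut-2-en-1-yl)phenyl]propan-1-one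
Product: 17 1-(5,7-dihydroxy-2,2-dimethyl-3,4-dihydro-2H-chromen-6-yl)-3-[4-hydroxy-3-(3-methylbut-2-en-1-yl)phenyl]propan-1-one (target)
Conditions: HCl (3 M aq), MeOH, 40 °C
Reagents that add atoms: none
Why: Acid-catalysed acetal exchange with methanol cleaves all three MOM ethers (the two next to the ketone leave most easily), and dilute acid at mild temperature should spare the prenyl alkene and not cyclise the liberated ortho-prenylphenol.

**Compound list**

1 | 5-bromobenzene-1,3-diol | Oc1cc(O)cc(Br)c1 | starting material
2 | 1-bromo-3,5-bis(methoxymethoxy)benzene | COCOc1cc(Br)cc(OCOC)c1 | intermediate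
3 | 4-chloro-2-methylbutan-2-ol | CC(C)(O)CCCl | starting material
4 | lithium 4-chloro-2-methylbutan-2-olate | CC(C)(CCCl)O[Li] | intermediate
5 | 3,5-bis(methoxymethoxy)benzyne (1,2-didehydro-3,5-bis(methoxymethoxy)benzene) | COCOC1=CC(OCOC)=CC#C1 | intermediate
6 | {2-[(4-chloro-2-methylbutan-2-yl)oxy]-4,6-bis(methoxymethoxy)phenyl}lithium | [Li]c1c(OCOC)cc(OCOC)cc1OC(C)(C)CCCl | intermediate
7 | 5,7-bis(methoxymethoxy)-2,2-dimethylchromane | CC1(C)CCc2c(OCOC)cc(OCOC)cc2O1 | intermediate
8 | methyl 3-(4-hydroxyphenyl)propanoate | COC(=O)CCc1ccc(O)cc1 | starting material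
9 | methyl 3-(3-bromo-4-hydroxyphenyl)propanoate | COC(=O)CCc1ccc(O)c(Br)c1 | intermediate
10 | methyl 3-[3-bromo-4-(methoxymethoxy)phenyl]propanoate | COC(=O)CCc1ccc(OCOC)c(Br)c1 | intermediate
11 | 1-bromo-3-methylbut-2-ene (prenyl bromide) | CC(C)=CCBr | starting material
12 | prenylzinc bromide | CC(C)=CC[Zn]Br | intermediate
13 | methyl 3-[4-(methoxymethoxy)-3-(3-methylbut-2-en-1-yl)phenyl]propanoate | COC(=O)CCc1ccc(OCOC)c(CC=C(C)C)c1 | intermediate
14 | N-methoxy-3-[4-(methoxymethoxy)-3-(3-methylbut-2-en-1-yl)phenyl]-N-methylpropanamide | CON(C)C(=O)CCc1ccc(OCOC)c(CC=C(C)C)c1 | intermediate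
15 | [5,7-bis(methoxymethoxy)-2,2-dimethylchroman-6-yl]lithium | CC1(C)CCc2c(OCOC)c([Li])c(OCOC)cc2O1 | intermediate
16 | 1-[5,7-bis(methoxymethoxy)-2,2-dimethyl-3,4-dihydro-2H-chromen-6-yl]-3-[4-(methoxymethoxy)-3-(3-methylbut-2-en-1-yl)phenyl]propan-1-one | CC1(C)CCc2c(OCOC)c(C(=O)CCc3ccc(OCOC)c(CC=C(C)C)c3)c(OCOC)cc2O1 | intermediate
17 | 1-(5,7-dihydroxy-2,2-dimethyl-3,4-dihydro-2H-chromen-6-yl)-3-[4-hydroxy-3-(3-methylbut-2-en-1-yl)phenyl]propan-1-one | CC(C)=CCc1cc(CCC(=O)c2c(O)cc3c(c2O)CCC(C)(C)O3)ccc1O | target

**Step count**

Total steps: 8. Longest linear sequence: 6 steps (steps 3, 4, 5, 6, 7, 8); the ring A branch (steps 1 and 2) joins at step 7.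

**Steps most likely to fail**

Step 2. The aryne may be captured by the amide base or by not yet eliminated aryllithium, the aryl carbanion may be protonated before the ring closes, or the chloro alkoxide may be lost by elimination or oxetane closure. The fallback uses known chemistry, sets out from 2 and comes back at 7. Palladium-catalysed hydroxylation of 2 (Pd2(dba)3, t-BuXPhos, KOH, dioxane–water, 100 °C) should give 3,5-bis(methoxymethoxy)phenol F1. Condensation of this phenol with 3-methylbut-2-enal in pyridine at 140 °C (ortho C-alkylation, dehydration to the ortho-quinone methide, oxa-6π electrocyclisation) should give 5,7-bis(methoxymethoxy)-2,2-dimethyl-2H-chromene F2. Hydrogenation of the chromene double bond (H2, Pd/C, EtOAc, rt) then gives 7.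

Step 7. Metalation may be diverted to C8, between the C7 acetal oxygen and ring oxygen O1, so that the acyl group enters the wrong ring position. The fallback uses a blocking group, sets out from 7 and comes back at 17. Lithiation and quench with Me3SiCl puts silicon on the competing position and should give 5,7-bis(methoxymethoxy)-2,2-dimethyl-8-(trimethylsilyl)chromane F3, in which C6 carries the only ring hydrogen. A second lithiation (n-BuLi, THF, 0 °C) and addition of 14 should give 1-[5,7-bis(methoxymethoxy)-2,2-dimethyl-8-(trimethylsilyl)chroman-6-yl]-3-[4-(methoxymethoxy)-3-(3-methylbut-2-en-1-yl)phenyl]propan-1-one F4. The acid treatment of step 8 then removes the silyl group by ipso-protonation of the electron-rich ring together with the three acetals and delivers 17.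

Step 5. The allyl unit may be transferred through its tertiary end to give the branched 1,1-dimethylallyl arene, the allylzinc reagent may homocouple, or oxidative addition beside the ortho acetal may be slow. The fallback replaces the cross-coupling by a sigmatropic route, sets out from 8 and comes back at 13. O-Alkylation of 8 with 3-chloro-3-methylbut-1-yne (K2CO3, KI, CuI cat., acetone, 60 °C) should give methyl 3-{4-[(2-methylbut-3-yn-2-yl)oxy]phenyl}propanoate F5. Semihydrogenation (H2, Pd/CaCO3 poisoned with Pb(OAc)2, quinoline, EtOAc) should give methyl 3-{4-[(2-methylbut-3-en-2-yl)oxy]phenyl}propanoate F6. Aromatic Claisen rearrangement (N,N-diethylaniline, 190 °C), whose [3,3] shift inverts the allyl unit, should give methyl 3-[4-hydroxy-3-(3-methylbut-2-en-1-yl)phenyl]propanoate F7. MOM protection under the conditions of step 4 then gives 13.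

**Further compounds**

F1 | step 2 | 3,5-bis(methoxymethoxy)phenol | COCOc1cc(O)cc(OCOC)c1
F2 | step 2 | 5,7-bis(methoxymethoxy)-2,2-dimethyl-2H-chromene | CC1(C)C=Cc2c(OCOC)cc(OCOC)cc2O1
F3 | step 7 | 5,7-bis(methoxymethoxy)-2,2-dimethyl-8-(trimethylsilyl)chromane | CC1(C)CCc2c(OCOC)cc(OCOC)c([Si](C)(C)C)c2O1
F4 | step 7 | 1-[5,7-bis(methoxymethoxy)-2,2-dimethyl-8-(trimethylsilyl)chroman-6-yl]-3-[4-(methoxymethoxy)-3-(3-methylbut-2-en-1-yl)phenyl]propan-1-one | CC1(C)CCc2c(OCOC)c(C(=O)CCc3ccc(OCOC)c(CC=C(C)C)c3)c(OCOC)c([Si](C)(C)C)c2O1
F5 | step 5 | methyl 3-{4-[(2-methylbut-3-yn-2-yl)oxy]phenyl}propanoate | COC(=O)CCc1ccc(OC(C)(C)C#C)cc1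
F6 | step 5 | methyl 3-{4-[(2-methylbut-3-en-2-yl)oxy]phenyl}propanoate | COC(=O)CCc1ccc(OC(C)(C)C=C)cc1
F7 | step 5 | methyl 3-[4-hydroxy-3-(3-methylbut-2-en-1-yl)phenyl]propanoate | COC(=O)CCc1ccc(O)c(CC=C(C)C)c1
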